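## The problem

The target is an open-chain diarylheptanoid whose saturated chain is numbered here C1 to C7, with C1 on ring A (4-hydroxyphenyl), C7 on ring B (3,4-dihydroxy-5-methoxyphenyl) and hydroxyl groups on C3 and C5 only. No ring has to be closed: the task is to join two arylethyl arms through a 1,3-diol and to fix the configuration of that diol. C3 and C5 are syn and the segment C2–C6 is locally mirror-symmetric, so that with two equal rings the compound would be meso; the absolute configuration (3S,5R in this numbering; 3R,5S in the systematic name, which counts from ring B) therefore says only which end of a syn diol carries which ring. The rings first differ at their meta substituents, six bonds from C3 and C5, so no reagent can read the difference and the sense must come from the order in which the chain is assembled. Either carbinol can control the other (a β-hydroxy ketone is reduced syn through a boron chelate), which is why the usual plans set one centre and relay it. The feature that allows more is this: C1–C2 and C3–C4 are two unbranched two-carbon units joined head to tail, each with its oxygen function on the odd carbon (C1 at the aldehyde level once ring A is thought away, C3 a carbinol), attached to the carbinol carbon C5 of a 3-arylpropyl unit, which is the pattern left by two acetaldehyde molecules added in turn to an aldehyde. O5 lies 1,5 to C1, so the chain can rest as a six-membered lactol (oxane ring O5, C1, C2, C3, C4, C5). Sensitive groups are the 3-methoxycatechol of ring B (air and base), the phenol of ring A, β-hydroxy aldehyde intermediates (retro-aldol, dehydration) and the aryl methyl ether, which must outlive the last deprotection and so rules out methyl as a protecting group.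

## Retrosynthesis

**16 to 15.** The two aryl O–CH2OMe bonds on ring B are cut in the protecting-group sense. Acetal protection is chosen over benzyl or silyl ethers because the ring B arm must be small, neutral and stable in aqueous buffer for the key step, and must later survive a Grignard reagent. The forward reaction only has to cleave two acetals with acid and leave the methyl ether.

**15 to 13 (through 14).** The C1–H bond of 15 is exchanged for C1–OH, and the ring A phenol for its benzyl ether. The para oxygen of ring A allows this: the C1–O bond of 14 is a p-hydroxybenzylic bond that hydrogenolysis removes, while C3–O and C5–O are not benzylic. The cost is one extra oxygen; the gain is that C1 may now be a carbonyl carbon.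

**13 to 10 and 11 (through 12).** The bond between C1 and ring A is cut. The neighbouring cuts (C1–C2 or C2–C3) would leave a short β-hydroxy carbonyl piece still to be extended. This cut leaves the whole chain C1–C7, both stereocenters and ring B in one piece, lactol 10, and ring A as the commercial Grignard reagent 11. The forward reaction is an aryl Grignard addition to a lactol, which reacts through its ring-opened magnesium dialkoxide 12; the new C1 carbinol need not be controlled.

**10 to 6 and two molecules of 7 (key disconnection).** Lactol 10 is the ring form of dihydroxy aldehyde 9, a 2,4-dideoxy aldose whose C5 carries the ring B arm. Cutting C2–C3 and then C4–C5 (through 8) removes two molecules of acetaldehyde 7 and leaves the achiral aldehyde 6. This one cut removes both stereocenters, two C–C bonds and four of the seven chain carbons. The forward reaction must add an unprotected acetaldehyde donor twice, each time with the same facial sense, and stop after two additions. That is the profile of a 2-deoxyribose-5-phosphate aldolase (DERA), selected so that its double addition gives the 3,5-syn diol with ring B on the acceptor side as the enantiomer required.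

**6 to 5 to 3 and 4, and 3 to 1 and 2.** The C6–C7 bond is cut as the C=C bond of enal 5, made by Wittig reaction of aldehyde 3 with the two-carbon ylide 4. Aldehyde 3 is the bis-MOM ether of commercial 5-hydroxyvanillin 1, made with chloromethyl methyl ether 2. Ring B is therefore bought with its oxygen pattern in place.

## Roads not taken

**Alternative 1:** (the most obvious) cut C4–C5 as an aldol bond. The enolate of commercial 4-[4-(benzyloxy)phenyl]butan-2-one, as its boron enolate from Ipc2BCl, would add to aldehyde 6 to give β-hydroxy ketone A1. A Narasaka–Prasad reduction (Et2BOMe, NaBH4) would then set C3, followed by the deprotections of steps 6 and 7. This is an acetate-type aldol of a methyl ketone with an unbranched aldehyde: there is no α-substituent to organise the transition state, so facial control is modest and rests on a stoichiometric chiral boron reagent. The second centre needs a separate cryogenic step. The chosen plan sets both centres in one catalytic operation from the same aldehyde 6 and needs no more steps.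

**Alternative 2:** cut C1=C2 and C6=C7 after raising C3 and C5 to ketones, as in curcuminoid biosynthesis. Boron-templated double condensation (B2O3, B(OBu)3, BuNH2) of pentane-2,4-dione with 1 and 4-hydroxybenzaldehyde would give the unsymmetrical curcuminoid A2. Hydrogenation (H2, Pd/C) would give β-diketone A3, and the key step would be reduction of A3 to the syn diol. The two carbonyl groups of A3 differ only through ring substituents seven or more bonds away, so no catalyst has a handle to choose between them, and even a perfectly syn-selective reduction would give the racemate. Catalyst-controlled hydrogenation of β-diketones also tends to the anti diol, and the mixed condensation gives A2 together with both symmetrical curcuminoids. The chosen plan never passes through a compound in which the two ends are equivalent.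

**Alternative 3:** cut C3–C4 by a boron 1,2-metalate rearrangement. Wittig methylenation of 6 and enantioselective diboration (B2pin2, Pt(dba)3, chiral phosphonite) would give 1,2-bis(boronate) A4. The carbamate A5, lithiated with s-BuLi and sparteine at −78 °C, would add to the primary boron of A4 and give 1,3-bis(boronate) A6 after migration; oxidation (H2O2, NaOH) would give the diol with retention. The logic is sound and fully reagent-controlled, but it needs two independent chiral controllers (one stoichiometric), selectivity between the primary and secondary boron of A4, organolithium chemistry next to aryl ethers (hence a third protecting group on ring A), and about four more steps. The enzyme replaces both controllers and works on unprotected hydroxyl groups.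

Key step: step 4

Remark: 1, 2, 4, 7 and 11 (as a THF solution) are bought; DERA is used as a recombinant enzyme preparation; chain locants C1–C7 are those defined under "The problem".

## Route

Step 1
Reactants: 1 3,4-dihydroxy-5-methoxybenzaldehyde (5-hydroxyvanillin); 2 chloromethyl methyl ether
Product: 3 3-methoxy-4,5-bis(methoxymethoxy)benzaldehyde
Conditions: MOMCl (2.6 equiv), K2CO3 (4 equiv), acetone, N2, 0 °C to rt
Reagents that add atoms: chloromethyl methyl ether 2, COCCl
Why: Williamson-type O-alkylation of both phenoxides; the aldehyde is inert. MOM ethers survive the ylide, hydrogenation, neutral buffer and the Grignard reagent, and are cleaved at the end by acid that leaves the aryl methyl ether untouched.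

Step 2
Reactants: 3 3-methoxy-4,5-bis(methoxymethoxy)benzaldehyde; 4 (triphenylphosphoranylidene)acetaldehyde
Product: 5 (2E)-3-[3-methoxy-4,5-bis(methoxymethoxy)phenyl]prop-2-enal
Conditions: 4 (1.1 equiv), toluene, 80 °C
Reagents that add atoms: (triphenylphosphoranylidene)acetaldehyde 4, O=CC=P(c1ccccc1)(c1ccccc1)c1ccccc1
Why: Wittig reaction of a stabilised formyl ylide; it adds C5 and C6 to the aldehyde carbon of 3 (future C7) and gives the E enal, whose geometry is erased in step 3.

Step 3
Reactants: 5 (2E)-3-[3-methoxy-4,5-bis(methoxymethoxy)phenyl]prop-2-enal
Product: 6 3-[3-methoxy-4,5-bis(methoxymethoxy)phenyl]propanal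
Conditions: H2 (1 atm, stopped after 1 equiv), 5% Pd/C, EtOAc, rt
Reagents that add atoms: none
Why: Heterogeneous hydrogenation; on palladium the conjugated C=C bond is reduced much faster than an aliphatic aldehyde, and aryl MOM ethers are not hydrogenolysed.

Step 4
Reactants: 6 3-[3-methoxy-4,5-bis(methoxymethoxy)phenyl]propanal; 7 acetaldehyde (two molecules)
Product: 10 lactol (4R,6R)-6-{2-[3-methoxy-4,5-bis(methoxymethoxy)phenyl]ethyl}oxane-2,4-diol as anomer mixture, via (3R)-hydroxy aldehyde 8 (not isolated), via open-chain (3R,5R)-dihydroxy aldehyde 9 (not isolated)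
Conditions: DERA (2-deoxyribose-5-phosphate aldolase, chosen from a panel to give (3R,5R)-9, cell-free extract), 6 (50 mM), 7 (2.5 equiv, syringe pump), triethanolamine buffer (0.1 M, pH 7.5), DMSO (15% v/v), N2, 25 °C
Reagents that add atoms: acetaldehyde 7, CC=O (two molecules)
Why: Proposed new method: DERA is a lysine-dependent Schiff-base aldolase whose active-site lysine turns acetaldehyde 7 into an enamine that adds to the aldehyde carbon of 6 (future C5), releases 8 by hydrolysis and repeats the cycle on 8 (future C3); the closest known reaction type is the DERA-catalysed tandem addition of two acetaldehyde units to chloroacetaldehyde and to 3-substituted propanals such as 3-azidopropanal and N-acylated 3-aminopropanals, which gives the 2,4-dideoxyhexose lactols used for statin side chains, and the new element is a 3-arylpropanal as acceptor. Nothing changes at the reacting centre, since 6 is an unbranched aldehyde whose first three carbons are those of the known acceptors, and its aryl group can lie in the solvent-open cleft where the phosphate ester of glyceraldehyde 3-phosphate normally binds. Both stereocenters are set by the enzyme alone: each enamine attack sets one carbinol, and the DERA chosen must give 5R and then 3R, which is the 3,5-syn diol with ring B on the side fixed by the direction of chain growth. The oxane ring of 10 closes by 6-exo-trig addition of the C5 hydroxyl to the C1 aldehyde of 9 (hemiacetal formation), which takes the aldehyde out of the equilibrium and stops the chain after exactly two units. The selectivity needed is cross-addition to 6 and 8 over self-addition of acetaldehyde, and it is secured by feeding 7 slowly into an excess of acceptor. MOM ethers keep ring B neutral, safe from oxidation and soluble in buffer with DMSO, and the enzyme should be one that resists inactivation by crotonaldehyde formed from 7.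

Step 5
Reactants: 10 lactol (4R,6R)-6-{2-[3-methoxy-4,5-bis(methoxymethoxy)phenyl]ethyl}oxane-2,4-diol; 11 [4-(benzyloxy)phenyl]magnesium bromide
Product: 13 (3R,5R)-1-[4-(benzyloxy)phenyl]-7-[3-methoxy-4,5-bis(methoxymethoxy)phenyl]heptane-1,3,5-triol as both C1 epimers, via bis(bromomagnesium) dialkoxide of the open-chain aldehyde 12 (not isolated)
Conditions: 11 (3.5 equiv), THF, −20 °C to rt; aq. NH4Cl
Reagents that add atoms: [4-(benzyloxy)phenyl]magnesium bromide 11, Br[Mg]c1ccc(OCc2ccccc2)cc1
Why: Grignard addition to a lactol: two equivalents of 11 deprotonate the two hydroxyls of 10, the lactolate opens to the aldehyde dialkoxide 12 and a third equivalent adds to its C1, forming the bond from C1 to ring A. The new C1 carbinol is uncontrolled and need not be controlled, since its oxygen is removed in step 6; C3 and C5 are not touched.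

Step 6
Reactants: 13 (3R,5R)-1-[4-(benzyloxy)phenyl]-7-[3-methoxy-4,5-bis(methoxymethoxy)phenyl]heptane-1,3,5-triol
Product: 15 (3S,5R)-1-(4-hydroxyphenyl)-7-[3-methoxy-4,5-bis(methoxymethoxy)phenyl]heptane-3,5-diol, via debenzylated phenol triol 14 (not isolated)
Conditions: H2 (3 bar), 10% Pd/C, EtOH–AcOH (10:1), rt
Reagents that add atoms: none
Why: Palladium-catalysed hydrogenolysis: the benzyl ether is cleaved first, and the resulting p-hydroxybenzylic alcohol 14 then loses its C1–O bond, the only benzylic C–O bond left; the C3 and C5 carbinols and the MOM acetals are inert in EtOH–AcOH. The descriptor at C3 changes from R to S only because C2 drops in priority when C1 loses its oxygen.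

Step 7
Reactants: 15 (3S,5R)-1-(4-hydroxyphenyl)-7-[3-methoxy-4,5-bis(methoxymethoxy)phenyl]heptane-3,5-diol
Product: 16 (3R,5S)-1-(3,4-dihydroxy-5-methoxyphenyl)-7-(4-hydroxyphenyl)heptane-3,5-diol (CNP0291714.1)
Conditions: HCl (2 M in degassed MeOH), argon, rt to 40 °C
Reagents that add atoms: none
Why: Acid-catalysed methanolysis of the two aryl MOM acetals (transacetalisation to dimethoxymethane); the methyl ether, the secondary alcohols and both stereocenters are unaffected, and degassed solvent protects the freed catechol from air.

## Compound list

1 | 3,4-dihydroxy-5-methoxybenzaldehyde (5-hydroxyvanillin) | COc1cc(C=O)cc(O)c1O | starting material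
2 | chloromethyl methyl ether | COCCl | starting material
3 | 3-methoxy-4,5-bis(methoxymethoxy)benzaldehyde | COc1cc(C=O)cc(OCOC)c1OCOC | intermediate
4 | (triphenylphosphoranylidene)acetaldehyde | O=CC=P(c1ccccc1)(c1ccccc1)c1ccccc1 | starting material
5 | (2E)-3-[3-methoxy-4,5-bis(methoxymethoxy)phenyl]prop-2-enal | COc1cc(/C=C/C=O)cc(OCOC)c1OCOC | intermediate
6 | 3-[3-methoxy-4,5-bis(methoxymethoxy)phenyl]propanal | COc1cc(CCC=O)cc(OCOC)c1OCOC | intermediate
7 | acetaldehyde | CC=O | starting material
8 | (3R)-3-hydroxy-5-[3-methoxy-4,5-bis(methoxymethoxy)phenyl]pentanal (not isolated) | O=CC[C@H](O)CCc1cc(OC)c(OCOC)c(OCOC)c1 | intermediate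
9 | (3R,5R)-3,5-dihydroxy-7-[3-methoxy-4,5-bis(methoxymethoxy)phenyl]heptanal (not isolated) | O=CC[C@H](O)C[C@H](O)CCc1cc(OC)c(OCOC)c(OCOC)c1 | intermediate
10 | (4R,6R)-6-{2-[3-methoxy-4,5-bis(methoxymethoxy)phenyl]ethyl}oxane-2,4-diol (anomer mixture) | OC1C[C@H](O)C[C@@H](CCc2cc(OC)c(OCOC)c(OCOC)c2)O1 | intermediate
11 | [4-(benzyloxy)phenyl]magnesium bromide | Br[Mg]c1ccc(OCc2ccccc2)cc1 | starting material
12 | (3R,5R)-3,5-bis(bromomagnesiooxy)-7-[3-methoxy-4,5-bis(methoxymethoxy)phenyl]heptanal, the bis(bromomagnesium) dialkoxide of the open-chain aldehyde (not isolated) | O=CC[C@H](O[Mg]Br)C[C@H](O[Mg]Br)CCc1cc(OC)c(OCOC)c(OCOC)c1 | intermediate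
13 | (3R,5R)-1-[4-(benzyloxy)phenyl]-7-[3-methoxy-4,5-bis(methoxymethoxy)phenyl]heptane-1,3,5-triol (both C1 epimers) | OC(C[C@H](O)C[C@H](O)CCc1cc(OC)c(OCOC)c(OCOC)c1)c1ccc(OCc2ccccc2)cc1 | intermediate
14 | (3R,5R)-1-(4-hydroxyphenyl)-7-[3-methoxy-4,5-bis(methoxymethoxy)phenyl]heptane-1,3,5-triol (both C1 epimers, not isolated) | OC(C[C@H](O)C[C@H](O)CCc1cc(OC)c(OCOC)c(OCOC)c1)c1ccc(O)cc1 | intermediate
15 | (3S,5R)-1-(4-hydroxyphenyl)-7-[3-methoxy-4,5-bis(methoxymethoxy)phenyl]heptane-3,5-diol | Oc1ccc(CC[C@H](O)C[C@H](O)CCc2cc(OC)c(OCOC)c(OCOC)c2)cc1 | intermediate
16 | (3R,5S)-1-(3,4-dihydroxy-5-methoxyphenyl)-7-(4-hydroxyphenyl)heptane-3,5-diol | COc1cc(CC[C@@H](O)C[C@@H](O)CCc2ccc(O)cc2)cc(O)c1O | target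

## Step count and least certain steps

Total steps: 7. Longest linear sequence: 7 (the route is linear; 2, 4, 7 and 11 are bought).

**Step 4 (key step, proposed new method).** The bulky, poorly water-soluble acceptor may be turned over so slowly that self-addition of acetaldehyde consumes the donor. The sequence may also stall after the first addition, or the enzyme may lose activity through aldehyde adducts over the long reaction time. The cause in each case is that 6 lies outside the acceptor range for which the enzyme is documented.

Fallback by known chemistry, setting out from 6: the boron enolate of commercial 4-[4-(benzyloxy)phenyl]butan-2-one (Ipc2BCl, Et3N, Et2O, −78 °C, using the enantiomer of the reagent that directs the enolate to the Si face of 6) is added to 6. This should give the β-hydroxy ketone (5R)-1-[4-(benzyloxy)phenyl]-5-hydroxy-7-[3-methoxy-4,5-bis(methoxymethoxy)phenyl]heptan-3-one F1. Narasaka–Prasad reduction (Et2BOMe, NaBH4, THF–MeOH, −78 °C) should give the syn diol (3S,5R)-1-[4-(benzyloxy)phenyl]-7-[3-methoxy-4,5-bis(methoxymethoxy)phenyl]heptane-3,5-diol F2. Hydrogenolysis of the benzyl ether (H2, Pd/C, EtOAc) rejoins the route at 15.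

**Step 5.** The basic Grignard reagent may deprotonate the α position of the ring-opened aldehyde dialkoxide 12 or trigger its retro-aldol cleavage faster than it adds, and ring opening of the lactolate may be slow; all follow from a free β-oxido aldehyde meeting a strong base.

Fallback, setting out from 10: a Nozaki–Hiyama–Kishi arylation with 1-(benzyloxy)-4-iodobenzene (CrCl2, catalytic NiCl2, DMF, rt) replaces the basic Grignard reagent by a non-basic arylchromium species that adds only to the aldehyde form. It returns directly to 13 and makes no new compound (F0).

**Step 6.** Cleavage of the C1–O bond may stall once the benzyl ether is gone, or the p-hydroxybenzylic cation may be captured by the C5 hydroxyl to close a 2-aryl-oxane before it is reduced; both arise because hydroxide is a poor leaving group and a free δ-hydroxyl sits in reach.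

Fallback, setting out from 13: peracetylation (Ac2O, pyridine, DMAP) gives the triacetate (3R,5R)-1-[4-(benzyloxy)phenyl]-7-[3-methoxy-4,5-bis(methoxymethoxy)phenyl]heptane-1,3,5-triyl triacetate F3, in which C1 carries a good leaving group and O5 is masked. Hydrogenolysis (H2, Pd/C, EtOAc) removes the benzylic acetate and the benzyl ether to give the diacetate (3S,5R)-1-(4-hydroxyphenyl)-7-[3-methoxy-4,5-bis(methoxymethoxy)phenyl]heptane-3,5-diyl diacetate F4. Methanolysis (K2CO3, MeOH) rejoins the route at 15.

## Further compounds

F1 | step 4 | (5R)-1-[4-(benzyloxy)phenyl]-5-hydroxy-7-[3-methoxy-4,5-bis(methoxymethoxy)phenyl]heptan-3-one | O=C(CCc1ccc(OCc2ccccc2)cc1)C[C@H](O)CCc1cc(OC)c(OCOC)c(OCOC)c1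
F2 | step 4 | (3S,5R)-1-[4-(benzyloxy)phenyl]-7-[3-methoxy-4,5-bis(methoxymethoxy)phenyl]heptane-3,5-diol | C(Oc1ccc(CC[C@H](O)C[C@H](O)CCc2cc(OC)c(OCOC)c(OCOC)c2)cc1)c1ccccc1
F0 | step 5 | none | none
F3 | step 6 | (3R,5R)-1-[4-(benzyloxy)phenyl]-7-[3-methoxy-4,5-bis(methoxymethoxy)phenyl]heptane-1,3,5-triyl triacetate (both C1 epimers) | CC(=O)OC(C[C@H](OC(C)=O)C[C@H](OC(C)=O)CCc1cc(OC)c(OCOC)c(OCOC)c1)c1ccc(OCc2ccccc2)cc1
F4 | step 6 | (3S,5R)-1-(4-hydroxyphenyl)-7-[3-methoxy-4,5-bis(methoxymethoxy)phenyl]heptane-3,5-diyl diacetate | Oc1ccc(CC[C@H](OC(C)=O)C[C@H](OC(C)=O)CCc2cc(OC)c(OCOC)c(OCOC)c2)cc1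
A1 | alternative 1 | (5R)-1-[4-(benzyloxy)phenyl]-5-hydroxy-7-[3-methoxy-4,5-bis(methoxymethoxy)phenyl]heptan-3-one | O=C(CCc1ccc(OCc2ccccc2)cc1)C[C@H](O)CCc1cc(OC)c(OCOC)c(OCOC)c1
A2 | alternative 2 | (1E,6E)-1-(3,4-dihydroxy-5-methoxyphenyl)-7-(4-hydroxyphenyl)hepta-1,6-diene-3,5-dione | COc1cc(/C=C/C(=O)CC(=O)/C=C/c2ccc(O)cc2)cc(O)c1O
A3 | alternative 2 | 1-(3,4-dihydroxy-5-methoxyphenyl)-7-(4-hydroxyphenyl)heptane-3,5-dione | COc1cc(CCC(=O)CC(=O)CCc2ccc(O)cc2)cc(O)c1O
A4 | alternative 3 | 2,2'-{(2S)-4-[3-methoxy-4,5-bis(methoxymethoxy)phenyl]butane-1,2-diyl}bis(4,4,5,5-tetramethyl-1,3,2-dioxaborolane) | CC1(C)OB(C[C@H](B2OC(C)(C)C(C)(C)O2)CCc2cc(OC)c(OCOC)c(OCOC)c2)OC1(C)C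
A5 | alternative 3 | 3-{4-[tri(propan-2-yl)silyloxy]phenyl}propyl di(propan-2-yl)carbamate | CC(C)N(C(C)C)C(=O)OCCCc1ccc(O[Si](C(C)C)(C(C)C)C(C)C)cc1
A6 | alternative 3 | 2,2'-[(3S,5R)-1-{4-[tri(propan-2-yl)silyloxy]phenyl}-7-[3-methoxy-4,5-bis(methoxymethoxy)phenyl]heptane-3,5-diyl]bis(4,4,5,5-tetramethyl-1,3,2-dioxaborolane), locants counted from ring A | CC(C)[Si](Oc1ccc(CC[C@H](B2OC(C)(C)C(C)(C)O2)C[C@H](B2OC(C)(C)C(C)(C)O2)CCc2cc(OC)c(OCOC)c(OCOC)c2)cc1)(C(C)C)C(C)C
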